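The data come from a simulation on assumed constants, noise included.

One turnover per minute, each catalyst making one target a minute, is the unit I reckon in. The south-west run holds 17.2% of target at 25.0 min on 1 mol% of free catalyst, which gives 0.688 min⁻¹, and this average count of targets per catalyst per minute, the turnover frequency, is what I carry.

| setting | south-west | south-east | gamma | delta | alpha | eta |
|---|---|---|---|---|---|---|
| substrate | 0.80 M | 0.80 M | 0.80 M | 0.80 M | 0.80 M | 0.80 M |
| coupling partner | 1.2 equiv | 1.2 equiv | 2.50 equiv | 2.50 equiv | 2.50 equiv | 2.50 equiv |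
| free catalyst | 1 mol% | 1 mol% | 1 mol% | 1 mol% | 1 mol% | 1 mol% |
| temperature | 25 °C | 47 °C | 55 °C | 15 °C |  | 35 °C |
| remark | run made earlier | run made earlier |  |  | at 55 °C until 10 min, from then on at 15 °C |  |
| time |  |  | 20 min | 20 min | 20 min | 20 min |

| run | time / min | target / % | substrate / % |
|---|---|---|---|
| south-west | 4.00 | 3.3 | 96.1 |
| south-west | 12.0 | 9.4 | 90.8 |
| south-west | 25.0 | 17.2 | 82.0 |
| south-west | 40.0 | 25.8 | 74.2 |
| south-west | 50.0 | 30.8 | 69.2 |
| south-west | 60.0 | 35.4 | 65.2 |
| south-west | 80.0 | 41.8 | 59.0 |
| south-east | 1.00 | 3.8 | 95.4 |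
| south-east | 3.00 | 10.4 | 89.4 |
| south-east | 6.00 | 18.0 | 80.1 |
| south-east | 8.00 | 23.1 | 75.9 |
| south-east | 12.0 | 30.5 | 70.4 |
| south-east | 15.0 | 34.5 | 66.2 |
| south-east | 20.0 | 39.9 | 59.5 |

(each reading ± 0.5 percentage points)



- the flask that comes out highest in amount of target, in percent of the substrate charged, or "all alike" when all lie within 1.5 percentage points (gamma / delta / alpha / eta / all alike)
- target at the end, in percent of the substrate charged, gamma
- target at the end, in percent of the substrate charged, delta
- target at the end, in percent of the substrate charged, alpha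
- target at the end, in percent of the substrate charged, eta

The south-east run reaches nearly the same conversion, 18.0%, at 6.00 min, so at like concentrations it gives 3.00 min⁻¹. I let each degree multiply the frequency by one constant factor, which puts it at 0.352 min⁻¹ at 15 °C, 1.34 min⁻¹ at 35 °C and 5.12 min⁻¹ at 55 °C. These figures hold for the partner charge of those runs, and going from 1.2 equiv to 2.50 equiv gives my upper edge, twice the frequency, if the rate follows [coupling partner] in full, while my lower edge assumes no gain.

By the charge the substrate is the limiting reagent, so the end the charge allows is full conversion, 100 turnovers per catalyst. I take the unreacted share to fall as exp(−t/τ), where τ is that count divided by the frequency.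

The ladder on the lower edge then runs from short to long: one turnover takes 0.195 min at 55 °C and 2.84 min at 15 °C, τ is 19.5 min at 55 °C, the flasks stand for 20 min, and τ is 284 min at 15 °C. So in my reckoning gamma stands a little longer than its τ and has time to curve over, while delta stands far shorter than its τ and stays on its straight start, with target growing in step with time and catalyst.

Time over τ, added stage by stage, is 1.02 for gamma, 0.548 for alpha, 0.269 for eta and 0.0705 for delta. I therefore commit to that order, to a lower edge of 64.1% in gamma, and to edges of 6.80% and 13.7% in delta.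

The forecast, reading a sag in the south-east run as “thermal catalyst death”, names gamma, with 69% in gamma, 58% in alpha, 47% in eta and 14.7% in delta, the last higher than my upper edge.

The flasks give 57.7% in gamma, 46.8% in alpha, 37.2% in eta and 9.93% in delta, so the order is mine. Delta lies inside my edges, but gamma stands lower than my lower edge.

    substrate + free catalyst ⇌ catalyst intermediate A (K = 1.00 M⁻¹, k = 0.310 M⁻¹ s⁻¹, Ea = 45.0 kJ mol⁻¹, ΔH = −14.0 kJ mol⁻¹)
    coupling partner + catalyst intermediate A ⇌ catalyst intermediate B (K = 0.400 M⁻¹, k = 0.110 M⁻¹ s⁻¹, Ea = 62.0 kJ mol⁻¹, ΔH = 36.0 kJ mol⁻¹)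
    catalyst intermediate B ⇌ released group + catalyst intermediate C (K = 65.0 M, k = 18.0 s⁻¹, Ea = 61.0 kJ mol⁻¹, ΔH = −9.00 kJ mol⁻¹)
    catalyst intermediate C → free catalyst + target (k = 0.140 s⁻¹, Ea = 72.0 kJ mol⁻¹)
    2 coupling partner → self-condensation product (k = 2.30 × 10⁻⁴ M⁻¹ s⁻¹, Ea = 78.0 kJ mol⁻¹)
    (constants at 35 °C)

Delta's 9.93% in 20 min on 1 mol% is a frequency of 0.497 min⁻¹, lower than the 0.688 min⁻¹ read at 25 °C and higher than my 0.352 min⁻¹. A frequency counts per catalyst, so for the neighbour of delta charged with 4 mol% of free catalyst I keep it and reckon 32.8% of target in the same time. That neighbour of delta holds 36.0% of target, which is 0.450 min⁻¹ per catalyst.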